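**Retrosynthetic overview**

1. Target 20 comes from its hexamethyl ether 19 by global O-demethylation; the C3 aryl group of 19 comes from decarboxylative arylation of C3 acid 14 with arylzinc 18, trans to C2.
2. The styryl arm comes from a Heck coupling of C6 bromide 11 with 4-methoxystyrene.
3. Feature used: O1, C2 (with its 2,4-dioxygenated phenyl), C3 and the oxygenated benzo ring C3a–C7a are a flavanone lacking its carbonyl carbon. The C3–C3a bond of 11 is therefore made by shifting the benzo carbon from C4 to C3 of (S)-flavanone 8, with C4 leaving the ring as CO2Me.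
4. Flavanone 8 comes from Rh-catalysed asymmetric 1,4-addition of boronic acid 7 to chromone 6, which comes from acetophenone 4 and aldehyde 1.
5. Ring order: the pyranone ring is formed in step 4 and contracted to the dihydrofuran in step 6; all four benzene rings are bought.

Key step: step 6

Assumption: the facial sense of the Rh catalyst in step 5 is not predicted here; the ligand antipode (written as S) is fixed in a trial run so that 8 has the 2S configuration.

**Route**

Step 1
Reactants: 1 4-bromo-2,6-dimethoxybenzaldehyde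
Product: 2 rac-1-(4-bromo-2,6-dimethoxyphenyl)ethan-1-ol
Conditions: MeMgBr (1.3 equiv), THF, 0 °C; then H2O/aq. NH4Cl
Reagents that add atoms: methylmagnesium bromide, C[Mg]Br
Why: Grignard 1,2-addition to the aldehyde is fast at 0 °C, where the aryl bromide does not exchange; the new carbinol centre is racemic and is removed in step 2.

Step 2
Reactants: 2 rac-1-(4-bromo-2,6-dimethoxyphenyl)ethan-1-ol
Product: 3 1-(4-bromo-2,6-dimethoxyphenyl)ethan-1-one
Conditions: Dess–Martin periodinane (1.2 equiv), CH2Cl2, rt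
Reagents that add atoms: none
Why: Dess–Martin oxidation converts the hindered benzylic alcohol into the aryl methyl ketone under neutral conditions that leave the bromide and ethers untouched.

Step 3
Reactants: 3 1-(4-bromo-2,6-dimethoxyphenyl)ethan-1-one
Product: 4 1-(4-bromo-2-hydroxy-6-methoxyphenyl)ethan-1-one
Conditions: BCl3 (1.2 equiv), CH2Cl2, −78 → 0 °C; then H2O
Reagents that add atoms: none
Why: Chelation-directed Lewis-acid ether cleavage removes only one methyl ortho to the carbonyl, because the resulting six-membered boron chelate deactivates the ketone towards a second cleavage.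

Step 4
Reactants: 4 1-(4-bromo-2-hydroxy-6-methoxyphenyl)ethan-1-one
Product: 6 7-bromo-5-methoxy-4H-chromen-4-one, via enaminone 5 (not isolated)
Conditions: Me2NCH(OMe)2 (2 equiv), PhMe, 100 °C; then conc. HCl, CH2Cl2, 40 °C
Reagents that add atoms: N,N-dimethylformamide dimethyl acetal, COC(OC)N(C)C
Why: Enaminone condensation at the methyl ketone followed by acid-promoted 6-endo oxa-Michael addition of the phenol and loss of dimethylamine is the standard chromone annulation for 3-unsubstituted chromones.

Step 5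
Reactants: 6 7-bromo-5-methoxy-4H-chromen-4-one; 7 (2,4-dimethoxyphenyl)boronic acid
Product: 8 (2S)-7-bromo-2-(2,4-dimethoxyphenyl)-5-methoxychroman-4-one
Conditions: 7 (3 equiv, in portions), [RhCl(C2H4)2]2 (2.5 mol%), (S)-MeO-F12-BIPHEP (5.5 mol%), aq. KOH (10 mol%), PhMe/H2O, 30 °C
Reagents that add atoms: none
Why: Hayashi–Miyaura Rh-catalysed asymmetric conjugate addition to the chromone, in which the aryl–Rh species of the electron-poor C2-symmetric bisphosphine inserts one face of the C2=C3 bond and thereby sets C2, while near-neutral, low-temperature conditions should avoid retro-oxa-Michael racemisation and leave the aryl bromide alone.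

Step 6
Reactants: 8 (2S)-7-bromo-2-(2,4-dimethoxyphenyl)-5-methoxychroman-4-one
Product: 11 methyl (2S,3S)-6-bromo-2-(2,4-dimethoxyphenyl)-4-methoxy-2,3-dihydro-1-benzofuran-3-carboxylate, via enol ether 9 (not isolated), via C3-thallated ketal 10 (not isolated)
Conditions: Tl(NO3)3·3H2O (1.2 equiv), HC(OMe)3, 0 °C → rt, short reaction time; then aq. NaHCO3
Reagents that add atoms: trimethyl orthoformate, COC(OC)OC; water, O; thallium(III) nitrate, [Tl+3].[O-][N+](=O)[O-].[O-][N+](=O)[O-].[O-][N+](=O)[O-] (atoms retained only in intermediate 10)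
Why: In the orthoformate the ketone is converted by the acidic Tl salt into enol ether 9, which is thallated at C3 anti to the C2 aryl group with methanol capture at C4 to give trans ketal 10; heterolysis of the C3–Tl bond (Tl(III) to Tl(I)) is coupled to a 1,2-shift of the benzo carbon C4a from C4 to C3, and the dimethoxycarbenium ion left at C4 collapses to the methyl ester on aqueous work-up. The closest known reaction type is the Tl(III) nitrate (or aryl-λ3-iodane)/trimethyl orthoformate oxidative ring contraction of flavanones to methyl trans-2-aryl-2,3-dihydrobenzofuran-3-carboxylates. The dihydrofuran ring (O1–C2–C3–C3a–C7a) is not closed by a cyclisation but arises by contraction of the pyranone, through formation of C3–C3a and extrusion of C4. C3 should be set trans to C2 because thallation is anti to the aryl group and the shift proceeds with inversion at C3 (C3–Tl antiperiplanar to C4–C4a in the diequatorial half-chair); C2 is carried over unchanged from 8, and the C3 configuration is not needed later since step 11 re-sets it. The step needs migration of C4a in preference to migration of the C2 aryl group (isoflavone) or loss of H-2 (flavone); this is secured by the C4 ketal oxygens, which make C4 the cation-accepting terminus, by the electron-rich migrating carbon flanked by O1 and the 5-OMe, and by the diequatorial conformer in which only C4–C4a is anti to Tl. Low temperature and short contact with the acid released should prevent ring-opening at C2 and attack on the dimethoxyarene.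

Step 7
Reactants: 11 methyl (2S,3S)-6-bromo-2-(2,4-dimethoxyphenyl)-4-methoxy-2,3-dihydro-1-benzofuran-3-carboxylate; 12 4-methoxystyrene
Product: 13 methyl (2S,3S)-2-(2,4-dimethoxyphenyl)-4-methoxy-6-[(E)-2-(4-methoxyphenyl)ethenyl]-2,3-dihydro-1-benzofuran-3-carboxylate
Conditions: 12 (1.3 equiv), Pd2(dba)3 (2.5 mol%), [HP(t-Bu)3]BF4 (10 mol%), Cy2NMe (1.2 equiv), dioxane, 25–40 °C
Reagents that add atoms: none
Why: Mizoroki–Heck coupling with a bulky trialkylphosphine runs near room temperature and gives the E-stilbene by syn insertion and syn β-hydride elimination, while the hindered amine is too weak to deprotonate C3 and open the ring by β-aryloxide elimination.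

Step 8
Reactants: 13 methyl (2S,3S)-2-(2,4-dimethoxyphenyl)-4-methoxy-6-[(E)-2-(4-methoxyphenyl)ethenyl]-2,3-dihydro-1-benzofuran-3-carboxylate
Product: 14 (2S,3S)-2-(2,4-dimethoxyphenyl)-4-methoxy-6-[(E)-2-(4-methoxyphenyl)ethenyl]-2,3-dihydro-1-benzofuran-3-carboxylic acid
Conditions: Me3SnOH (5 equiv), 1,2-dichloroethane, 80 °C; then 5% aq. HCl
Reagents that add atoms: trimethyltin hydroxide, C[Sn](C)(C)O
Why: Trimethyltin hydroxide cleaves methyl esters under essentially neutral conditions, which avoids the enolate at C3 that would expel the O1 aryloxide (E1cB ring-opening) under ordinary saponification.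

Step 9
Reactants: 14 (2S,3S)-2-(2,4-dimethoxyphenyl)-4-methoxy-6-[(E)-2-(4-methoxyphenyl)ethenyl]-2,3-dihydro-1-benzofuran-3-carboxylic acid
Product: 15 1,3-dioxoisoindolin-2-yl (2S,3S)-2-(2,4-dimethoxyphenyl)-4-methoxy-6-[(E)-2-(4-methoxyphenyl)ethenyl]-2,3-dihydro-1-benzofuran-3-carboxylate
Conditions: N-hydroxyphthalimide (1.1 equiv), DIC (1.1 equiv), CH2Cl2, rt, no DMAP; filtration through a short silica pad
Reagents that add atoms: N-hydroxyphthalimide, O=C1c2ccccc2C(=O)N1O
Why: Carbodiimide esterification with the acidic N-hydroxyphthalimide gives the redox-active ester without added base, so the activated ester cannot undergo base-induced ring-opening.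

Step 10
Reactants: 16 1-bromo-3,5-dimethoxybenzene
Product: 18 (3,5-dimethoxyphenyl)zinc chloride, via arylmagnesium bromide 17 (not isolated)
Conditions: Mg turnings, LiCl, THF, rt; then ZnCl2 (1.0 equiv), THF, 0 °C → rt; used as a titrated solution
Reagents that add atoms: zinc chloride, Cl[Zn]Cl; magnesium, [Mg] (retained only in intermediate 17)
Why: LiCl-assisted magnesium insertion into the aryl bromide and transmetalation to zinc give the functional-group-tolerant arylzinc nucleophile needed for the Negishi-type coupling.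

Step 11
Reactants: 15 1,3-dioxoisoindolin-2-yl (2S,3S)-2-(2,4-dimethoxyphenyl)-4-methoxy-6-[(E)-2-(4-methoxyphenyl)ethenyl]-2,3-dihydro-1-benzofuran-3-carboxylate; 18 (3,5-dimethoxyphenyl)zinc chloride
Product: 19 (2S,3S)-3-(3,5-dimethoxyphenyl)-2-(2,4-dimethoxyphenyl)-4-methoxy-6-[(E)-2-(4-methoxyphenyl)ethenyl]-2,3-dihydro-1-benzofuran
Conditions: 18 (3 equiv), NiCl2·glyme (20 mol%), 4,4'-di-tert-butyl-2,2'-bipyridine (40 mol%), THF/DMF, 25 °C
Reagents that add atoms: none
Why: Ni-catalysed decarboxylative Negishi-type arylation of a redox-active ester, in which single-electron reduction by aryl–Ni(I) releases CO2 and phthalimide anion to give the planar benzylic C3 radical, which is captured by aryl–Ni and reductively eliminated on the face anti to the C2 aryl group, so C3 should be re-formed trans to C2 (2S,3S).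

Step 12
Reactants: 19 (2S,3S)-3-(3,5-dimethoxyphenyl)-2-(2,4-dimethoxyphenyl)-4-methoxy-6-[(E)-2-(4-methoxyphenyl)ethenyl]-2,3-dihydro-1-benzofuran
Product: 20 4-[(2S,3S)-3-(3,5-dihydroxyphenyl)-4-hydroxy-6-[(E)-2-(4-hydroxyphenyl)ethenyl]-2,3-dihydro-1-benzofuran-2-yl]benzene-1,3-diol
Conditions: BBr3 (12 equiv), CH2Cl2, −78 → 0 °C; then MeOH/H2O
Reagents that add atoms: none
Why: BBr3 cleaves all six aryl methyl ethers by Lewis-acid activation and bromide attack at methyl, and because C3 is configurationally inert any reversible ionisation of the activated C2–O1 bond should reclose to the trans isomer with the same absolute configuration.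

**Compound list**

1 | 4-bromo-2,6-dimethoxybenzaldehyde | COc1cc(Br)cc(OC)c1C=O | starting material
2 | rac-1-(4-bromo-2,6-dimethoxyphenyl)ethan-1-ol | CC(O)c1c(OC)cc(Br)cc1OC | intermediate
3 | 1-(4-bromo-2,6-dimethoxyphenyl)ethan-1-one | CC(=O)c1c(OC)cc(Br)cc1OC | intermediate
4 | 1-(4-bromo-2-hydroxy-6-methoxyphenyl)ethan-1-one | CC(=O)c1c(O)cc(Br)cc1OC | intermediate
5 | (E)-1-(4-bromo-2-hydroxy-6-methoxyphenyl)-3-(dimethylamino)prop-2-en-1-one | CN(C)/C=C/C(=O)c1c(O)cc(Br)cc1OC | intermediate (not isolated)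
6 | 7-bromo-5-methoxy-4H-chromen-4-one | O=c1ccoc2cc(Br)cc(OC)c12 | intermediate
7 | (2,4-dimethoxyphenyl)boronic acid | COc1ccc(B(O)O)c(OC)c1 | starting material
8 | (2S)-7-bromo-2-(2,4-dimethoxyphenyl)-5-methoxychroman-4-one | O=C1C[C@@H](c2ccc(OC)cc2OC)Oc2cc(Br)cc(OC)c21 | intermediate
9 | (2S)-7-bromo-2-(2,4-dimethoxyphenyl)-4,5-dimethoxy-2H-chromene (enol ether) | COC1=C[C@@H](c2ccc(OC)cc2OC)Oc2cc(Br)cc(OC)c21 | intermediate (not isolated)
10 | [7-bromo-2-(2,4-dimethoxyphenyl)-4,4,5-trimethoxychroman-3-yl]thallium(III) dinitrate, Tl trans to the C2 aryl group, C2 arranged as in 8 | COC1(OC)[C@H]([Tl](O[N+](=O)[O-])O[N+](=O)[O-])[C@@H](c2ccc(OC)cc2OC)Oc2cc(Br)cc(OC)c21 | intermediate (not isolated)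
11 | methyl (2S,3S)-6-bromo-2-(2,4-dimethoxyphenyl)-4-methoxy-2,3-dihydro-1-benzofuran-3-carboxylate (trans) | Brc1cc(OC)c2c(c1)O[C@H](c1ccc(OC)cc1OC)[C@H]2C(=O)OC | intermediate
12 | 4-methoxystyrene | COc1ccc(C=C)cc1 | starting material
13 | methyl (2S,3S)-2-(2,4-dimethoxyphenyl)-4-methoxy-6-[(E)-2-(4-methoxyphenyl)ethenyl]-2,3-dihydro-1-benzofuran-3-carboxylate | COc1ccc(/C=C/c2cc(OC)c3c(c2)O[C@H](c2ccc(OC)cc2OC)[C@H]3C(=O)OC)cc1 | intermediate
14 | (2S,3S)-2-(2,4-dimethoxyphenyl)-4-methoxy-6-[(E)-2-(4-methoxyphenyl)ethenyl]-2,3-dihydro-1-benzofuran-3-carboxylic acid | COc1ccc(/C=C/c2cc(OC)c3c(c2)O[C@H](c2ccc(OC)cc2OC)[C@H]3C(=O)O)cc1 | intermediate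
15 | 1,3-dioxoisoindolin-2-yl (2S,3S)-2-(2,4-dimethoxyphenyl)-4-methoxy-6-[(E)-2-(4-methoxyphenyl)ethenyl]-2,3-dihydro-1-benzofuran-3-carboxylate | COc1ccc(/C=C/c2cc(OC)c3c(c2)O[C@H](c2ccc(OC)cc2OC)[C@H]3C(=O)ON2C(=O)c3ccccc3C2=O)cc1 | intermediate
16 | 1-bromo-3,5-dimethoxybenzene | COc1cc(Br)cc(OC)c1 | starting material
17 | (3,5-dimethoxyphenyl)magnesium bromide | COc1cc([Mg]Br)cc(OC)c1 | intermediate (not isolated)
18 | (3,5-dimethoxyphenyl)zinc chloride | COc1cc([Zn]Cl)cc(OC)c1 | intermediate
19 | (2S,3S)-3-(3,5-dimethoxyphenyl)-2-(2,4-dimethoxyphenyl)-4-methoxy-6-[(E)-2-(4-methoxyphenyl)ethenyl]-2,3-dihydro-1-benzofuran | COc1ccc(/C=C/c2cc(OC)c3c(c2)O[C@H](c2ccc(OC)cc2OC)[C@H]3c2cc(OC)cc(OC)c2)cc1 | intermediate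
20 | 4-[(2S,3S)-3-(3,5-dihydroxyphenyl)-4-hydroxy-6-[(E)-2-(4-hydroxyphenyl)ethenyl]-2,3-dihydro-1-benzofuran-2-yl]benzene-1,3-diol | Oc1ccc(/C=C/c2cc(O)c3c(c2)O[C@H](c2ccc(O)cc2O)[C@H]3c2cc(O)cc(O)c2)cc1 | target

**Step count and risks**

Total steps: 12. Longest linear sequence: 11 (steps 1–9, 11 and 12; step 10 prepares the arylzinc reagent).

Steps most likely to fail:

1. Step 6 (ring contraction). The electron-rich C2 aryl group may migrate instead of the benzo carbon, or H-2 may be lost to give the flavone. The acid released may also open the ring at C2 and erode its configuration, or the oxidant may attack the dimethoxyarene. Fallback, from 8: C3 is acylated (LiHMDS, THF, −78 °C; CF3CO2CH2CF3) to (2S)-7-bromo-2-(2,4-dimethoxyphenyl)-5-methoxy-3-(trifluoroacetyl)chroman-4-one F1. Detrifluoroacetylative diazo transfer (MsN3, Et3N, H2O, MeCN) then gives the 3-diazochroman-4-one F2. Photochemical Wolff rearrangement of F2 in MeOH (365 nm) can only shift the carbonyl-bound benzo carbon to C3, so the same C3–C3a bond forms through the ketene. This should give 11 together with its cis C3-epimer, methyl (2S,3R)-6-bromo-2-(2,4-dimethoxyphenyl)-4-methoxy-2,3-dihydro-1-benzofuran-3-carboxylate F3, which is equilibrated to the trans ester (cat. NaOMe, MeOH, 0 °C). The route is rejoined at 11.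

2. Step 11 (decarboxylative arylation). The hindered benzylic C3 radical may dimerise, the alkylnickel may lose the C2 hydrogen and aromatise to the benzofuran, the activated ester may decompose before coupling, or capture may be insufficiently trans-selective. Fallback, from 15: base-free photochemical decarboxylative borylation (B2cat2, DMAc, 450 nm, which the stilbene does not absorb; then pinacol, Et3N) should give the trans C3 pinacol boronate, 2-[(2S,3S)-2-(2,4-dimethoxyphenyl)-4-methoxy-6-[(E)-2-(4-methoxyphenyl)ethenyl]-2,3-dihydro-1-benzofuran-3-yl]-4,4,5,5-tetramethyl-1,3,2-dioxaborolane F4. Stereoretentive Suzuki–Miyaura coupling of this secondary benzylic boronate with 1-iodo-3,5-dimethoxybenzene (Pd2(dba)3, PPh3, Ag2O, DME, 85 °C) rejoins the route at 19.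

3. Step 5 (asymmetric conjugate addition). Protodeboronation of the ortho-substituted, electron-rich boronic acid may outpace transmetalation, insertion into the 5-methoxychromone may be sluggish, and the product may racemise by base-induced ring-opening. Fallback, from 4: Claisen–Schmidt condensation with 2,4-dimethoxybenzaldehyde (KOH, EtOH, rt) gives (E)-1-(4-bromo-2-hydroxy-6-methoxyphenyl)-3-(2,4-dimethoxyphenyl)prop-2-en-1-one F5. Oxa-Michael cyclisation (NaOAc, EtOH, reflux) gives racemic 7-bromo-2-(2,4-dimethoxyphenyl)-5-methoxychroman-4-one F6. Kinetic resolution by Ru–TsDPEN asymmetric transfer hydrogenation (RuCl(p-cymene)(TsDPEN), HCO2H/Et3N, to just past half conversion, catalyst antipode chosen to consume the 2R ketone) reduces the unwanted enantiomer to cis-(2R,4R)-7-bromo-2-(2,4-dimethoxyphenyl)-5-methoxychroman-4-ol F7 and leaves the 2S ketone. The route is rejoined at 8.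

**Further compounds**

F1 | step 6 | (2S)-7-bromo-2-(2,4-dimethoxyphenyl)-5-methoxy-3-(trifluoroacetyl)chroman-4-one (C3 unassigned, enolisable) | O=C1C(C(=O)C(F)(F)F)[C@@H](c2ccc(OC)cc2OC)Oc2cc(Br)cc(OC)c21
F2 | step 6 | 7-bromo-3-diazo-2-(2,4-dimethoxyphenyl)-5-methoxychroman-4-one, C2 arranged as in 8 | O=C1C(=[N+]=[N-])[C@@H](c2ccc(OC)cc2OC)Oc2cc(Br)cc(OC)c21
F3 | step 6 | methyl (2S,3R)-6-bromo-2-(2,4-dimethoxyphenyl)-4-methoxy-2,3-dihydro-1-benzofuran-3-carboxylate (cis) | Brc1cc(OC)c2c(c1)O[C@H](c1ccc(OC)cc1OC)[C@@H]2C(=O)OC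
F4 | step 11 | 2-[(2S,3S)-2-(2,4-dimethoxyphenyl)-4-methoxy-6-[(E)-2-(4-methoxyphenyl)ethenyl]-2,3-dihydro-1-benzofuran-3-yl]-4,4,5,5-tetramethyl-1,3,2-dioxaborolane (trans) | COc1ccc(/C=C/c2cc(OC)c3c(c2)O[C@H](c2ccc(OC)cc2OC)[C@H]3B2OC(C)(C)C(C)(C)O2)cc1
F5 | step 5 | (E)-1-(4-bromo-2-hydroxy-6-methoxyphenyl)-3-(2,4-dimethoxyphenyl)prop-2-en-1-one | COc1ccc(/C=C/C(=O)c2c(O)cc(Br)cc2OC)c(OC)c1
F6 | step 5 | rac-7-bromo-2-(2,4-dimethoxyphenyl)-5-methoxychroman-4-one | O=C1CC(c2ccc(OC)cc2OC)Oc2cc(Br)cc(OC)c21
F7 | step 5 | (2R,4R)-7-bromo-2-(2,4-dimethoxyphenyl)-5-methoxychroman-4-ol (cis) | O[C@@H]1C[C@H](c2ccc(OC)cc2OC)Oc2cc(Br)cc(OC)c21
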